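**Retrosynthetic overview**

- Feature: ring A of the target (C1, C2, C3, C4, C4a, C8a) is a phthaloyl unit. Its C1 and C4 carbonyls sit on the adjacent arene carbons C8a and C4a, and the C2=C3 alkene between them carries the side chain on C2 and hydrogen on C3, which is the footprint of a terminal alkyne.
- Key disconnection: C1–C2 and C3–C4 are cut back to a 3,6-dimethoxyphthaloyl cobaltacycle and the terminal alkyne (R)-6-methylhept-5-en-1-yn-3-yl 2-methylpropanoate. The cobaltacycle comes from insertion of ClCo(PPh3)3 into the strained acyl–acyl bond of 3,6-dimethoxybenzocyclobutene-1,2-dione.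
- Dione: aryne [2+2] cycloaddition of 2-bromo-1,4-dimethoxybenzene with 1,1-diethoxyethene, ketal hydrolysis, benzylic gem-dibromination, hydrolysis.
- Alkyne: Weinreb amide of 4-methylpent-3-enoic acid, silyl ynone, asymmetric transfer hydrogenation (sets the carbinol carbon as R), desilylation, isobutyrylation.
- Ring order: benzene ring bought; four-membered ring (step 1); five-membered cobaltacycle (step 4); quinone ring A (step 10); the 5,8-diol is freed last by oxidative demethylation and reduction (step 11).

Key step: step 10

Remark: the name is taken to mean the 2-methylpropanoate ester of (R)-shikonin, as the SMILES shows. The 5,8-dihydroxy-1,4-naphthoquinone tautomers interconvert rapidly, so the tautomer drawn is not distinguished from the one with the quinone in the other ring.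

Remark: in the SMILES of the cobalt complexes each donor bond from phosphorus or nitrogen to cobalt is drawn as a single bond with a positive formal charge on the donor atom and a matching negative formal charge on cobalt; the complexes are neutral.

**Route**

Step 1
Reactants: 1 2-bromo-1,4-dimethoxybenzene; 2 1,1-diethoxyethene
Product: 5 3,6-dimethoxybenzocyclobutenone, via 3,6-dimethoxybenzyne 3 (not isolated), via 7,7-diethoxy-2,5-dimethoxybicyclo[4.2.0]octa-1,3,5-triene 4 (not isolated)
Conditions: NaNH2 (2.5 equiv), 2 (2 equiv), THF, reflux; then 1 M aq. HCl, THF, rt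
Reagents that add atoms: water, O
Why: NaNH2 should remove the hydrogen between Br and OMe and expel bromide to give the symmetrical aryne, which undergoes the stepwise [2+2] cycloaddition with the electron-rich ketene acetal to a single ketal that dilute acid hydrolyses to the ketone (aryne [2+2] cycloaddition, ketal hydrolysis).

Step 2
Reactants: 5 3,6-dimethoxybenzocyclobutenone
Product: 6 2,2-dibromo-3,6-dimethoxybenzocyclobutenone
Conditions: N-bromosuccinimide (2.2 equiv), dibenzoyl peroxide (cat.), PhCF3 (or CCl4), reflux, hν
Reagents that add atoms: N-bromosuccinimide, O=C1CCC(=O)N1Br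
Why: Wohl–Ziegler radical bromination should take place at the only benzylic CH2, which is also alpha to the carbonyl, and stop at the gem-dibromide because no further C–H is left there.

Step 3
Reactants: 6 2,2-dibromo-3,6-dimethoxybenzocyclobutenone
Product: 7 3,6-dimethoxybenzocyclobutene-1,2-dione
Conditions: 50% aq. H2SO4, 55 °C
Reagents that add atoms: water, O
Why: Acid hydrolysis of the alpha,alpha-dibromo ketone (gem-dihalide hydrolysis) should give the second carbonyl, the acidic medium being chosen because the strained dione is opened by base but not by acid.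

Step 4
Reactants: 7 3,6-dimethoxybenzocyclobutene-1,2-dione
Product: 9 chloro(dimethylglyoxime)(pyridine)(3,6-dimethoxyphthaloyl)cobalt, via chlorobis(triphenylphosphine)(3,6-dimethoxyphthaloyl)cobalt 8 (not isolated)
Conditions: ClCo(PPh3)3 (1.05 equiv), PhCl, rt, N2; then dimethylglyoxime (1.1 equiv), pyridine, rt; complex precipitated and washed free of PPh3
Reagents that add atoms: ClCo(PPh3)3, Cl[Co-3]([P+](c1ccccc1)(c1ccccc1)c1ccccc1)([P+](c1ccccc1)(c1ccccc1)c1ccccc1)[P+](c1ccccc1)(c1ccccc1)c1ccccc1; dimethylglyoxime, CC(=NO)C(C)=NO; pyridine, c1ccncc1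
Why: Oxidative addition of electron-rich monovalent cobalt into the strained acyl–acyl bond should give the five-membered diacyl metallacycle of trivalent cobalt, and substitution of both phosphines by neutral N,N-bound dimethylglyoxime and pyridine should give the air-stable octahedral complex that takes up alkynes readily (strain-release C–C bond activation, ligand exchange).

Step 5
Reactants: 10 4-methylpent-3-enoic acid
Product: 12 N-methoxy-N,4-dimethylpent-3-enamide, via 1-(4-methylpent-3-enoyl)imidazole 11 (not isolated)
Conditions: 1,1'-carbonyldiimidazole (1.1 equiv), CH2Cl2, 0 °C to rt; then MeNH(OMe)·HCl (1.2 equiv), rt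
Reagents that add atoms: N,O-dimethylhydroxylamine hydrochloride, CNOC.Cl
Why: Acyl imidazolide formation and aminolysis (amide coupling) run near neutrality, which should keep the beta,gamma-alkene out of conjugation.

Step 6
Reactants: 12 N-methoxy-N,4-dimethylpent-3-enamide; 13 ethynyltrimethylsilane
Product: 16 6-methyl-1-(trimethylsilyl)hept-5-en-1-yn-3-one, via lithium (trimethylsilyl)acetylide 14 (not isolated), via lithium hemiaminal alkoxide 15 (not isolated)
Conditions: 13, n-BuLi, THF, −78 °C; then 12, −78 to 0 °C; inverse quench into cold 1 M aq. HCl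
Reagents that add atoms: none
Why: Addition of the acetylide to the Weinreb amide should give a chelated tetrahedral lithium adduct that collapses only on the acid quench, so the ynone forms without over-addition and without contact with base (Weinreb ketone synthesis).

Step 7
Reactants: 16 6-methyl-1-(trimethylsilyl)hept-5-en-1-yn-3-one
Product: 17 (R)-6-methyl-1-(trimethylsilyl)hept-5-en-1-yn-3-ol
Conditions: Ru[(R,R)-TsNCH(Ph)CH(Ph)NH](p-cymene) (1 mol %, preformed from RuCl[(R,R)-TsDPEN](p-cymene) and KOH), i-PrOH, rt
Reagents that add atoms: none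
Why: In the Noyori asymmetric transfer hydrogenation of ynones the alkynyl group takes the place that the aryl group has in aryl ketones, so the (R,R)-ligand should deliver hydride to the face that gives the (R)-carbinol, and the base-free amido catalyst should leave the acidic alpha-CH2 and the beta,gamma-alkene alone.

Step 8
Reactants: 17 (R)-6-methyl-1-(trimethylsilyl)hept-5-en-1-yn-3-ol
Product: 18 (R)-6-methylhept-5-en-1-yn-3-ol
Conditions: K2CO3 (0.2 equiv), MeOH, 0 °C to rt
Reagents that add atoms: none
Why: Carbonate-catalysed methanolysis of the alkynyl C–Si bond (protodesilylation) should free the terminal alkyne without touching the carbinol stereocenter.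

Step 9
Reactants: 18 (R)-6-methylhept-5-en-1-yn-3-ol
Product: 19 (R)-6-methylhept-5-en-1-yn-3-yl 2-methylpropanoate
Conditions: (i-PrCO)2O (1.5 equiv), Et3N, 4-(dimethylamino)pyridine (cat.), CH2Cl2, 0 °C to rt
Reagents that add atoms: isobutyric anhydride, CC(C)C(=O)OC(=O)C(C)C
Why: Nucleophile-catalysed acyl transfer to the secondary alcohol takes place at oxygen, so the configuration at carbon is retained.

Step 10
Reactants: 9 chloro(dimethylglyoxime)(pyridine)(3,6-dimethoxyphthaloyl)cobalt; 19 (R)-6-methylhept-5-en-1-yn-3-yl 2-methylpropanoate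
Product: 20 (R)-1-(5,8-dimethoxy-1,4-dioxo-1,4-dihydronaphthalen-2-yl)-4-methylpent-3-en-1-yl 2-methylpropanoate
Conditions: 19 (1.3 equiv), CoCl2·6H2O (Lewis-acid promoter), MeCN, 75 °C, N2
Reagents that add atoms: none
Why: The Lewis acid CoCl2·6H2O should labilise chloride or pyridine on octahedral 9 and open a site at the trivalent cobalt; the terminal alkyne of 19 then coordinates and inserts into one acyl–cobalt bond to give a seven-membered acyl(alkenyl)cobaltacycle, and C–C reductive elimination forms the second bond and releases monovalent cobalt, so ring A appears directly at the quinone oxidation level. The closest known reaction type is the naphthoquinone synthesis from phthaloylcobalt dimethylglyoxime complexes and alkynes, which is established for alkoxy-substituted phthaloyl units and for terminal and oxygen-bearing alkynes. Six-membered ring A is closed by a metal-templated [4+2] annulation in which the diacyl unit C1–C8a–C4a–C4 takes up the two alkyne carbons as C2 and C3, one bond by migratory insertion and the other by reductive elimination. No stereocenter is formed; the propargylic stereocenter of 19 is a spectator, and a silver-free promoter is chosen so that no 1,3-acyloxy shift or ionisation of the propargylic ester can scramble it. The step needs chemoselectivity for the alkyne over the trisubstituted alkene, which the much stronger binding and faster insertion of alkynes at cobalt should secure, and it needs no regiocontrol, because the mirror plane of the 3,6-dimethoxyphthaloyl unit exchanges its two acyl carbons and both insertion orientations give the same quinone.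

Step 11
Reactants: 20 (R)-1-(5,8-dimethoxy-1,4-dioxo-1,4-dihydronaphthalen-2-yl)-4-methylpent-3-en-1-yl 2-methylpropanoate
Product: 22 isobutylshikonin, via naphthalene-1,4,5,8-tetraone diquinone 21 (not isolated)
Conditions: AgO (6 equiv), 6 M HNO3, acetone, 0 °C, a few minutes, extraction into CHCl3; then aq. Na2S2O4, rt, work-up in air
Reagents that add atoms: water, O
Why: Oxidative demethylation of the p-dimethoxyarene ring by AgO in nitric acid (water adds to the ring carbons and methanol leaves) should give the diquinone, and its two-electron reduction by dithionite should give the 5,8-dihydroxy-1,4-naphthoquinone, the short contact at 0 °C being meant to spare the trisubstituted alkene, the ester and the untouched stereocenter.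

**Compound list**

1 | 2-bromo-1,4-dimethoxybenzene | COc1ccc(OC)c(Br)c1 | starting material
2 | 1,1-diethoxyethene | C=C(OCC)OCC | starting material
3 | 3,6-dimethoxybenzyne | COC1=CC=C(OC)C#C1 | intermediate
4 | 7,7-diethoxy-2,5-dimethoxybicyclo[4.2.0]octa-1,3,5-triene | CCOC1(OCC)Cc2c(OC)ccc(OC)c21 | intermediate
5 | 3,6-dimethoxybenzocyclobutenone | COc1ccc(OC)c2c1CC2=O | intermediate
6 | 2,2-dibromo-3,6-dimethoxybenzocyclobutenone | COc1ccc(OC)c2c1C(Br)(Br)C2=O | intermediate
7 | 3,6-dimethoxybenzocyclobutene-1,2-dione | COc1ccc(OC)c2c1C(=O)C2=O | intermediate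
8 | chlorobis(triphenylphosphine)(3,6-dimethoxyphthaloyl)cobalt (five-membered diacyl metallacycle of trivalent cobalt) | COc1ccc(OC)c2c1C(=O)[Co-2](Cl)([P+](c1ccccc1)(c1ccccc1)c1ccccc1)([P+](c1ccccc1)(c1ccccc1)c1ccccc1)C2=O | intermediate
9 | chloro(dimethylglyoxime)(pyridine)(3,6-dimethoxyphthaloyl)cobalt (octahedral complex of trivalent cobalt, dimethylglyoxime neutral and bound through both nitrogens) | COc1ccc(OC)c2c1C(=O)[Co-3]3(Cl)([n+]1ccccc1)([N+](O)=C(C)C(C)=[N+]3O)C2=O | intermediate
10 | 4-methylpent-3-enoic acid | CC(C)=CCC(=O)O | starting material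
11 | 1-(4-methylpent-3-enoyl)imidazole | CC(C)=CCC(=O)n1ccnc1 | intermediate
12 | N-methoxy-N,4-dimethylpent-3-enamide | CC(C)=CCC(=O)N(C)OC | intermediate
13 | ethynyltrimethylsilane | C#C[Si](C)(C)C | starting material
14 | lithium (trimethylsilyl)acetylide | [Li]C#C[Si](C)(C)C | intermediate
15 | lithium 3-[methoxy(methyl)amino]-6-methyl-1-(trimethylsilyl)hept-5-en-1-yn-3-olate (racemic tetrahedral adduct) | CC(C)=CCC(O[Li])(C#C[Si](C)(C)C)N(C)OC | intermediate
16 | 6-methyl-1-(trimethylsilyl)hept-5-en-1-yn-3-one | CC(C)=CCC(=O)C#C[Si](C)(C)C | intermediate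
17 | (R)-6-methyl-1-(trimethylsilyl)hept-5-en-1-yn-3-ol | CC(C)=CC[C@@H](O)C#C[Si](C)(C)C | intermediate
18 | (R)-6-methylhept-5-en-1-yn-3-ol | CC(C)=CC[C@@H](O)C#C | intermediate
19 | (R)-6-methylhept-5-en-1-yn-3-yl 2-methylpropanoate | CC(C)=CC[C@@H](OC(=O)C(C)C)C#C | intermediate
20 | (R)-1-(5,8-dimethoxy-1,4-dioxo-1,4-dihydronaphthalen-2-yl)-4-methylpent-3-en-1-yl 2-methylpropanoate | CC(C)=CC[C@@H](OC(=O)C(C)C)C1=CC(=O)c2c(OC)ccc(OC)c2C1=O | intermediate
21 | (R)-4-methyl-1-(1,4,5,8-tetraoxo-1,4,5,8-tetrahydronaphthalen-2-yl)pent-3-en-1-yl 2-methylpropanoate | CC(C)=CC[C@@H](OC(=O)C(C)C)C1=CC(=O)C2=C(C1=O)C(=O)C=CC2=O | intermediate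
22 | isobutylshikonin, (R)-1-(5,8-dihydroxy-1,4-dioxo-1,4-dihydronaphthalen-2-yl)-4-methylpent-3-en-1-yl 2-methylpropanoate | CC(C)=CC[C@@H](OC(=O)C(C)C)C1=CC(=O)c2c(O)ccc(O)c2C1=O | target

**Step count**

Total: 11 steps. Longest linear sequence: 7 steps (steps 5, 6, 7, 8, 9, 10, 11 from 4-methylpent-3-enoic acid); the dione arm is 6 steps (steps 1, 2, 3, 4, 10, 11).

**Steps most likely to fail**

Step 10. Uptake of the branched, ester-bearing alkyne at cobalt may be slow, so that Lewis-acid ionisation or 1,3-acyloxy shift of the propargylic ester and cobalt-mediated alkyne oligomerisation compete with the annulation. The fallback sets out from dione 7 and alcohol 18 and comes back at 20. Alcohol 18 would be silylated (TBSCl, imidazole, DMF) to (R)-tert-butyldimethyl[(6-methylhept-5-en-1-yn-3-yl)oxy]silane F1. Its lithium acetylide (n-BuLi, THF, −78 °C) would be added to one of the two equivalent carbonyls of 7 to give 8-hydroxy-2,5-dimethoxy-8-[(3R)-3-(tert-butyldimethylsilyloxy)-6-methylhept-5-en-1-yn-1-yl]bicyclo[4.2.0]octa-1,3,5-trien-7-one F2 as a mixture of carbinol epimers. Thermolysis in refluxing p-xylene should open the four-membered ring to the ketene, close it on the alkyne and shift the hydroxyl hydrogen to C3 (Moore rearrangement of a 4-alkynyl-4-hydroxycyclobutenone), giving 2-[(1R)-1-(tert-butyldimethylsilyloxy)-4-methylpent-3-enyl]-5,8-dimethoxy-1,4-naphthoquinone F3. HF·pyridine in THF would free 2-[(1R)-1-hydroxy-4-methylpent-3-enyl]-5,8-dimethoxy-1,4-naphthoquinone F4, and acylation under the conditions of step 9 would give 20.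

Step 11. The dimethoxyarene ring, deactivated by the two quinone carbonyls, may resist oxidation, so that attack on the trisubstituted alkene or decay of the diquinone outruns demethylation. The fallback sets out from 20 and comes back at 22. Reductive acetylation (Zn dust, Ac2O, Et3N, rt) would give (R)-1-(1,4-diacetoxy-5,8-dimethoxynaphthalen-2-yl)-4-methylpent-3-en-1-yl 2-methylpropanoate F5, in which the dimethoxy ring is an electron-rich naphthalene ring. (NH4)2Ce(NO3)6 in aqueous MeCN at 0 °C should then demethylate that ring oxidatively to (R)-1-(1,4-diacetoxy-5,8-dioxo-5,8-dihydronaphthalen-2-yl)-4-methylpent-3-en-1-yl 2-methylpropanoate F6. Mild cleavage of the two aryl acetates (NH4OAc, aqueous MeOH, rt), which should spare the hindered secondary isobutyrate, would give the 5,8-dihydroxy-1,4-naphthoquinone; this is 22, because tautomerism returns the quinone to the substituted ring.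

Step 2. Electrophilic bromination of the electron-rich dimethoxyarene ring may compete with the radical benzylic bromination, and the second bromination may stall. The fallback sets out from 1, bypasses 5 and 6, and comes back at 7. Methyl dimethoxyacetate would be converted (lithium diisopropylamide, TBSCl, THF, −78 °C) into the tetra-oxygenated ketene silyl acetal tert-butyl(dimethyl)[(1,2,2-trimethoxyethenyl)oxy]silane F7. Aryne 3, generated from 1 with lithium 2,2,6,6-tetramethylpiperidide (THF, −78 °C to rt) in the presence of F7, should give the [2+2] adduct tert-butyl(dimethyl)[(2,5,7,8,8-pentamethoxybicyclo[4.2.0]octa-1,3,5-trien-7-yl)oxy]silane F8, which already has both ring carbons at the carbonyl oxidation level. Aqueous acid hydrolysis of the two acetal carbons (CF3CO2H/H2O, then 50% aq. H2SO4 if the dimethyl ketal persists) would give 7.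

**Further compounds**

F1 | step 10 | (R)-tert-butyldimethyl[(6-methylhept-5-en-1-yn-3-yl)oxy]silane | CC(C)=CC[C@@H](O[Si](C)(C)C(C)(C)C)C#C
F2 | step 10 | 8-hydroxy-2,5-dimethoxy-8-[(3R)-3-(tert-butyldimethylsilyloxy)-6-methylhept-5-en-1-yn-1-yl]bicyclo[4.2.0]octa-1,3,5-trien-7-one (both C8 epimers) | CC(C)=CC[C@@H](O[Si](C)(C)C(C)(C)C)C#CC1(O)C(=O)c2c(OC)ccc(OC)c21
F3 | step 10 | 2-[(1R)-1-(tert-butyldimethylsilyloxy)-4-methylpent-3-enyl]-5,8-dimethoxy-1,4-naphthoquinone | CC(C)=CC[C@@H](O[Si](C)(C)C(C)(C)C)C1=CC(=O)c2c(OC)ccc(OC)c2C1=O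
F4 | step 10 | 2-[(1R)-1-hydroxy-4-methylpent-3-enyl]-5,8-dimethoxy-1,4-naphthoquinone | CC(C)=CC[C@@H](O)C1=CC(=O)c2c(OC)ccc(OC)c2C1=O
F5 | step 11 | (R)-1-(1,4-diacetoxy-5,8-dimethoxynaphthalen-2-yl)-4-methylpent-3-en-1-yl 2-methylpropanoate | CC(C)=CC[C@@H](OC(=O)C(C)C)c1cc(OC(C)=O)c2c(OC)ccc(OC)c2c1OC(C)=O
F6 | step 11 | (R)-1-(1,4-diacetoxy-5,8-dioxo-5,8-dihydronaphthalen-2-yl)-4-methylpent-3-en-1-yl 2-methylpropanoate | CC(C)=CC[C@@H](OC(=O)C(C)C)c1cc(OC(C)=O)c2C(=O)C=CC(=O)c2c1OC(C)=O
F7 | step 2 | tert-butyl(dimethyl)[(1,2,2-trimethoxyethenyl)oxy]silane | COC(OC)=C(OC)O[Si](C)(C)C(C)(C)C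
F8 | step 2 | tert-butyl(dimethyl)[(2,5,7,8,8-pentamethoxybicyclo[4.2.0]octa-1,3,5-trien-7-yl)oxy]silane (racemic) | COc1ccc(OC)c2c1C(OC)(OC)C2(OC)O[Si](C)(C)C(C)(C)C
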